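**Retrosynthetic overview**
- Target 29 ⇐ C3 oxidation and desilylation ⇐ C12–C13 Negishi union of bicyclic iodide 17 with E-vinyl iodide 24 (geranyl bromide plus a propargyl unit, then carboalumination/iodination).
- 17 ⇐ keto ester 11: C8 ketone → exocyclic methylene → α-epoxide → hydride (gives 8α-OH/8β-CH3 and reduces the ester to the C12 alcohol).
- 11 ⇐ octalone 8 + Me2CuLi + tert-butyl bromoacetate 9. The feature used: in ring B the carbinol carbon C8 is flanked by the chain-bearing C9 and by the methyl-bearing fusion carbon C10, whose methyl is cis to the C5 hydrogen (cis-fused rings A/B). A ketone at C8 makes C9=C10 an enone with C10 as β and C9 as α carbon.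
- 8 ⇐ 6-methoxy-2-tetralone 1: rings A and B are present from the start (the anisole ring becomes ring B by Birch reduction), so no ring is formed in the route. The temporary C3 carbinol comes from a CBS reduction and C5 follows C3 by equilibration.

Key step: step 6

Remark: terpenoid numbering is used (C1–C10 decalin, C3 ketone, C4 gem-dimethyl, C5 fusion CH, C8 carbinol, C9 chain carbon, C10 angular-methyl carbon, C11/C12 chain methylenes, C13=C14 first chain alkene), α/β refer to the drawing with the C10 methyl β, and the target SMILES is read as 5S,8R,9R,10S, i.e. C5–H, C10–CH3, the C9 chain and the C8 methyl all β and C8–OH α (cis-fused decalin).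

**Route**

Step 1
Reactants: 1 6-methoxy-2-tetralone
Product: 3 6-methoxy-1,1-dimethyl-3,4-dihydronaphthalen-2(1H)-one, via 6-methoxy-1-methyl-2-tetralone 2 (not isolated)
Conditions: NaH (2.2 equiv), MeI (2.5 equiv), THF, 0 to 20 °C
Reagents that add atoms: iodomethane, CI
Why: Double enolate C-alkylation, in which the benzylic C1 of the 2-tetralone is the more acidic α-position and is methylated twice through the aryl-conjugated enolate, installing the future C4 gem-dimethyl group.

Step 2
Reactants: 3 6-methoxy-1,1-dimethyl-3,4-dihydronaphthalen-2(1H)-one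
Product: 4 (R)-6-methoxy-1,1-dimethyl-1,2,3,4-tetrahydronaphthalen-2-ol
Conditions: (S)-Me-CBS oxazaborolidine (10 mol %), BH3·SMe2, THF, −20 °C; MeOH quench
Reagents that add atoms: none
Why: Corey–Bakshi–Shibata reduction, in which the ketone binds the oxazaborolidine–borane complex with the quaternary CMe2Ar side as the large group, so the catalyst sets the (R)-carbinol (future C3, a temporary control element).

Step 3
Reactants: 4 (R)-6-methoxy-1,1-dimethyl-1,2,3,4-tetrahydronaphthalen-2-ol
Product: 5 (R)-6-methoxy-1,1-dimethyl-1,2,3,4,5,8-hexahydronaphthalen-2-ol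
Conditions: Li, NH3(l), THF, t-BuOH, −78 to −33 °C; solid NH4Cl
Reagents that add atoms: none
Why: Birch reduction of an alkyl-substituted anisole should give the 2,5-dihydroanisole with the methoxy-bearing carbon and both fusion carbons left on double bonds, while the homobenzylic alkoxide is inert.

Step 4
Reactants: 5 (R)-6-methoxy-1,1-dimethyl-1,2,3,4,5,8-hexahydronaphthalen-2-ol
Product: 7 (4aS,6R)-6-hydroxy-5,5-dimethyl-4,4a,5,6,7,8-hexahydronaphthalen-2(3H)-one, via β,γ-unsaturated hydroxy ketone 6 (not isolated)
Conditions: 1 M HCl, MeOH, 20 °C; then NaOMe (cat.), MeOH, 20 °C; recrystallisation, mother liquor returned to the NaOMe equilibration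
Reagents that add atoms: water, O
Why: Enol ether hydrolysis gives 6, which conjugates through its dienol so that C5 (C4a) is created by reversible γ-protonation under thermodynamic control by C3, the favoured epimer having ring A as a chair with the hydroxyl equatorial and the C3 and C5 hydrogens cis; since this bias is only that of an equatorial over an axial hydroxyl, the minor epimer is removed by crystallisation and re-equilibrated.

Step 5
Reactants: 7 (4aS,6R)-6-hydroxy-5,5-dimethyl-4,4a,5,6,7,8-hexahydronaphthalen-2(3H)-one
Product: 8 (4aS,6R)-6-(tert-butyldimethylsilyloxy)-5,5-dimethyl-4,4a,5,6,7,8-hexahydronaphthalen-2(3H)-one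
Conditions: TBSCl, imidazole, DMAP (cat.), DMF, 45 °C
Reagents that add atoms: tert-butyldimethylsilyl chloride, CC(C)(C)[Si](C)(C)Cl
Why: Silyl ether formation on the only hydroxyl, where the neopentyl-type equatorial carbinol needs DMF and gentle warming and the enone and C5 are untouched by imidazole.

Step 6
Reactants: 8 (4aS,6R)-6-(tert-butyldimethylsilyloxy)-5,5-dimethyl-4,4a,5,6,7,8-hexahydronaphthalen-2(3H)-one; 9 tert-butyl bromoacetate
Product: 11 tert-butyl (3α-TBSO-4,4,10β-trimethyl-8-oxo-5β-decalin-9β-yl)acetate (cis-fused keto ester), via lithium enolate 10 (not isolated)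
Conditions: Me2CuLi (from CuI and 2 MeLi), Et2O, −20 to 0 °C; then 9 (3 equiv), HMPA, THF, −40 to 20 °C
Reagents that add atoms: lithium dimethylcuprate (made in the flask from methyllithium and CuI), [Li+].C[Cu-]C
Why: Me2CuLi forms a π-complex with the enone of 8 and transfers methyl to C10 through a β-cuprio (trivalent copper) enolate, leaving the regiodefined C8–C9 lithium enolate 10, which is C-alkylated by the SN2-active bromoacetate 9 once HMPA breaks up the copper–lithium aggregates; the closest known reaction type is conjugate addition of a Gilman cuprate to a bicyclic octalone with capture of the enolate by an activated halide. No ring is closed; the new bonds are C10–CH3 and C9–C11. C10 is controlled by C5: methyl adds to the β-face, anti to the C5–C4 bond (the γ-substituent of the enone) and away from the axial 4α-methyl that lies 1,3 to the α-face of C10, so the methyl ends cis to the C5 hydrogen, equatorial on ring A and axial on ring B. C9 is controlled by the folded cis-decalin: its α-face is screened by C4 and the 4α-methyl, so the electrophile should enter from the convex β-face, which is also the equatorial, thermodynamically preferred position, and because C9 stays α to the C8 ketone any α-epimer can be converged with base. The step needs β-face selectivity at C10 and C-alkylation at the hindered C9 without enolate migration to C7; the first is secured by the C5 stereocentre together with the C4 gem-dimethyl group, the second by generating the enolate only between C8 and C9 and using an excess of a highly reactive halide at low temperature.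

Step 7
Reactants: 11 cis-fused keto ester
Product: 12 tert-butyl (3α-TBSO-4,4,10β-trimethyl-8-methylene-5β-decalin-9β-yl)acetate
Conditions: Ph3PCH3Br, KOtBu, toluene, 20 to 80 °C
Reagents that add atoms: methyltriphenylphosphonium bromide, C[P+](c1ccccc1)(c1ccccc1)c1ccccc1.[Br-]
Why: Wittig methylenation with Ph3P=CH2 in warm toluene should convert the hindered C8 ketone into the exocyclic alkene, the tert-butyl ester being inert to the ylide and C9 already in its equatorial, thermodynamic configuration.

Step 8
Reactants: 12 methylene ester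
Product: 13 tert-butyl ester carrying the C8 spiro-epoxide with oxygen α (3α-TBSO; 5β-H; 9β arm; 10β-methyl)
Conditions: mCPBA, NaHCO3, CH2Cl2, 0 °C
Reagents that add atoms: 3-chloroperoxybenzoic acid, OOC(=O)c1cccc(Cl)c1
Why: Prilezhaev epoxidation, in which the peracid should reach the only alkene from the equatorial α-side because the axial β-trajectory is 1,3-diaxial to the C10 methyl, so C8 is set by C10 with the epoxide oxygen α.

Step 9
Reactants: 13 α-epoxy ester
Product: 14 diol with 8α-OH/8β-CH3 and a 9β-CH2CH2OH arm (3α-TBSO; 5β-H; 10β-methyl)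
Conditions: LiAlH4, THF, 0 to 65 °C; Fieser work-up
Reagents that add atoms: none
Why: Hydride reduction, in which LiAlH4 opens the 1,1-disubstituted epoxide at its CH2 terminus (SN2, C8–O bond untouched, so the 8α-carbinol with a β-methyl results) and reduces the tert-butyl ester to the C12 alcohol while the TBS ether survives.

Step 10
Reactants: 14 diol
Product: 16 C12 primary alcohol with the C8 oxygen as trimethylsilyl ether (3α-TBSO), via bis(trimethylsilyl) ether 15 (not isolated)
Conditions: TMSOTf (2.5 equiv), 2,6-lutidine, CH2Cl2, −78 to 0 °C; then MeOH, K2CO3, 0 °C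
Reagents that add atoms: trimethylsilyl triflate, C[Si](C)(C)OS(=O)(=O)C(F)(F)F
Why: Exhaustive silylation followed by selective methanolysis, the primary trimethylsilyl ether being cleaved far faster than the hindered tertiary one, which keeps the C8 oxygen masked so that it cannot close a tetrahydrofuran ring onto C12 once C12 is activated.

Step 11
Reactants: 16 C12 alcohol
Product: 17 C12 iodide (9β-CH2CH2I; 8α-OTMS; 3α-TBSO)
Conditions: I2, PPh3, imidazole, CH2Cl2, 0 °C
Reagents that add atoms: iodine, II
Why: Appel-type iodination converts the primary alcohol into the iodide by SN2 displacement of the oxyphosphonium group under imidazole-buffered conditions that both silyl ethers tolerate.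

Step 12
Reactants: 18 1-(trimethylsilyl)propyne; 19 geranyl bromide
Product: 21 (E)-trimethyl(6,10-dimethylundeca-5,9-dien-1-yn-1-yl)silane, via 3-lithio-1-(trimethylsilyl)propyne 20 (not isolated)
Conditions: n-BuLi, THF, −78 °C; then 19, −78 to 0 °C
Reagents that add atoms: none
Why: Propargylic lithiation followed by SN2 alkylation at the primary carbon of the allylic bromide should give the enyne with the E-alkene intact, the silyl group blocking the acetylenic terminus.

Step 13
Reactants: 21 silyl dienyne
Product: 22 (E)-6,10-dimethylundeca-5,9-dien-1-yne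
Conditions: K2CO3, MeOH, 20 °C
Reagents that add atoms: none
Why: Base-mediated methanolysis of the alkynyl C–Si bond frees the terminal alkyne without touching the alkenes.

Step 14
Reactants: 22 (E)-6,10-dimethylundeca-5,9-dien-1-yne
Product: 24 (1E,5E)-1-iodo-2,6,10-trimethylundeca-1,5,9-triene, via alkenyldimethylalane 23 (not isolated)
Conditions: Me3Al, Cp2ZrCl2, CH2Cl2, 0 to 20 °C; then I2, THF, −30 to 0 °C
Reagents that add atoms: trimethylaluminium, C[Al](C)C; iodine, II
Why: Zirconium-catalysed carboalumination (Negishi) adds methyl and aluminium syn across the terminal alkyne with methyl on the internal carbon, and iodinolysis with retention gives the E-trisubstituted vinyl iodide, which fixes the C13=C14 geometry.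

Step 15
Reactants: 17 C12 iodide; 24 (1E,5E)-1-iodo-2,6,10-trimethylundeca-1,5,9-triene
Product: 27 coupled bis-silyl ether (full C30 skeleton; 3α-TBSO; 8α-OTMS), via alkyllithium 25 (not isolated), via alkylzinc chloride 26 (not isolated)
Conditions: t-BuLi (2.1 equiv), Et2O, −78 °C; ZnCl2, THF, −78 to 20 °C; then 24, Pd(PPh3)4 (5 mol %), THF, 20 °C
Reagents that add atoms: none
Why: Negishi coupling, in which iodine–lithium exchange and transmetalation to zinc give a primary alkylzinc that couples with the alkenyl iodide under zerovalent palladium catalysis with retention of the E-geometry, forming the C12–C13 bond.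

Step 16
Reactants: 27 coupled bis-silyl ether
Product: 28 3α,8α-diol (target skeleton with C3 carbinol)
Conditions: TBAF, THF, 50 °C
Reagents that add atoms: none
Why: Fluoride-mediated desilylation removes the tertiary trimethylsilyl and the hindered secondary TBS ether under basic conditions that spare the tertiary carbinol and the trisubstituted alkenes.

Step 17
Reactants: 28 3α,8α-diol
Product: 29 IN0671
Conditions: Dess–Martin periodinane, NaHCO3, CH2Cl2, 0 to 20 °C
Reagents that add atoms: none
Why: Dess–Martin oxidation converts the secondary C3 alcohol into the ketone, the tertiary C8 alcohol cannot be oxidised, and the buffered medium leaves the polyene untouched.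

**Compound list**

1 | 6-methoxy-2-tetralone | COc1ccc2c(c1)CCC(=O)C2 | starting material
2 | 6-methoxy-1-methyl-2-tetralone (racemic) | COc1ccc2c(c1)CCC(=O)C2C | intermediate
3 | 6-methoxy-1,1-dimethyl-3,4-dihydronaphthalen-2(1H)-one | COc1ccc2c(c1)CCC(=O)C2(C)C | intermediate
4 | (R)-6-methoxy-1,1-dimethyl-1,2,3,4-tetrahydronaphthalen-2-ol | COc1ccc2c(c1)CC[C@@H](O)C2(C)C | intermediate
5 | (R)-6-methoxy-1,1-dimethyl-1,2,3,4,5,8-hexahydronaphthalen-2-ol | COC1=CCC2=C(C1)CC[C@@H](O)C2(C)C | intermediate
6 | (R)-6-hydroxy-5,5-dimethyl-3,4,5,6,7,8-hexahydronaphthalen-2(1H)-one | O=C1CCC2=C(C1)CC[C@@H](O)C2(C)C | intermediate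
7 | (4aS,6R)-6-hydroxy-5,5-dimethyl-4,4a,5,6,7,8-hexahydronaphthalen-2(3H)-one | O=C1C=C2CC[C@@H](O)C(C)(C)[C@H]2CC1 | intermediate
8 | (4aS,6R)-6-(tert-butyldimethylsilyloxy)-5,5-dimethyl-4,4a,5,6,7,8-hexahydronaphthalen-2(3H)-one (C8 ketone, C9=C10, 5β-H, 3α-OTBS) | O=C1C=C2CC[C@@H](O[Si](C)(C)C(C)(C)C)C(C)(C)[C@H]2CC1 | intermediate
9 | tert-butyl bromoacetate | CC(C)(C)OC(=O)CBr | starting material
10 | lithium C8–C9 enolate of the 10β-methyl-5β-H cis-decalone (3α-OTBS) | [Li]OC1=C[C@@]2(C)CC[C@@H](O[Si](C)(C)C(C)(C)C)C(C)(C)[C@H]2CC1 | intermediate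
11 | tert-butyl (3α-TBSO-4,4,10β-trimethyl-8-oxo-5β-decalin-9β-yl)acetate | CC(C)(C)OC(=O)C[C@@H]1[C@@]2(C)CC[C@@H](O[Si](C)(C)C(C)(C)C)C(C)(C)[C@H]2CCC1=O | intermediate
12 | tert-butyl (3α-TBSO-4,4,10β-trimethyl-8-methylene-5β-decalin-9β-yl)acetate | CC(C)(C)OC(=O)C[C@@H]1[C@@]2(C)CC[C@@H](O[Si](C)(C)C(C)(C)C)C(C)(C)[C@H]2CCC1=C | intermediate
13 | C8 spiro-epoxide (oxygen α) of 12 | CC(C)(C)OC(=O)C[C@@H]1[C@@]2(C)CC[C@@H](O[Si](C)(C)C(C)(C)C)C(C)(C)[C@H]2CC[C@]13CO3 | intermediate
14 | diol: 8α-OH, 8β-CH3, 9β-CH2CH2OH, 3α-OTBS, 5β-H, 10β-CH3 | OCC[C@@H]1[C@@]2(C)CC[C@@H](O[Si](C)(C)C(C)(C)C)C(C)(C)[C@H]2CC[C@@]1(C)O | intermediate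
15 | bis(trimethylsilyl) ether of 14 | C[Si](C)(C)OCC[C@@H]1[C@@]2(C)CC[C@@H](O[Si](C)(C)C(C)(C)C)C(C)(C)[C@H]2CC[C@@]1(C)O[Si](C)(C)C | intermediate
16 | C12 alcohol with 8α-OTMS and 3α-OTBS | OCC[C@@H]1[C@@]2(C)CC[C@@H](O[Si](C)(C)C(C)(C)C)C(C)(C)[C@H]2CC[C@@]1(C)O[Si](C)(C)C | intermediate
17 | C12 iodide with 8α-OTMS and 3α-OTBS | ICC[C@@H]1[C@@]2(C)CC[C@@H](O[Si](C)(C)C(C)(C)C)C(C)(C)[C@H]2CC[C@@]1(C)O[Si](C)(C)C | intermediate
18 | 1-(trimethylsilyl)propyne | CC#C[Si](C)(C)C | starting material
19 | geranyl bromide | CC(C)=CCC/C(C)=C/CBr | starting material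
20 | 3-lithio-1-(trimethylsilyl)propyne | [Li]CC#C[Si](C)(C)C | intermediate
21 | (E)-trimethyl(6,10-dimethylundeca-5,9-dien-1-yn-1-yl)silane | CC(C)=CCC/C(C)=C/CCC#C[Si](C)(C)C | intermediate
22 | (E)-6,10-dimethylundeca-5,9-dien-1-yne | CC(C)=CCC/C(C)=C/CCC#C | intermediate
23 | (1E,5E)-(2,6,10-trimethylundeca-1,5,9-trien-1-yl)dimethylalane | CC(C)=CCC/C(C)=C/CC/C(C)=C/[Al](C)C | intermediate
24 | (1E,5E)-1-iodo-2,6,10-trimethylundeca-1,5,9-triene | CC(C)=CCC/C(C)=C/CC/C(C)=C/I | intermediate
25 | C12 alkyllithium from 17 | [Li]CC[C@@H]1[C@@]2(C)CC[C@@H](O[Si](C)(C)C(C)(C)C)C(C)(C)[C@H]2CC[C@@]1(C)O[Si](C)(C)C | intermediate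
26 | C12 alkylzinc chloride from 17 | Cl[Zn]CC[C@@H]1[C@@]2(C)CC[C@@H](O[Si](C)(C)C(C)(C)C)C(C)(C)[C@H]2CC[C@@]1(C)O[Si](C)(C)C | intermediate
27 | coupled product with 3α-OTBS and 8α-OTMS | CC(C)=CCC/C(C)=C/CC/C(C)=C/CC[C@@H]1[C@@]2(C)CC[C@@H](O[Si](C)(C)C(C)(C)C)C(C)(C)[C@H]2CC[C@@]1(C)O[Si](C)(C)C | intermediate
28 | 3α,8α-diol | CC(C)=CCC/C(C)=C/CC/C(C)=C/CC[C@@H]1[C@@]2(C)CC[C@@H](O)C(C)(C)[C@H]2CC[C@@]1(C)O | intermediate
29 | IN0671 (5S,8R,9R,10S) | CC(C)=CCC/C(C)=C/CC/C(C)=C/CC[C@@H]1[C@@]2(C)CCC(=O)C(C)(C)[C@H]2CC[C@@]1(C)O | target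

**Step count and risks**

Total steps: 17. Longest linear sequence: 14 steps (steps 1–11 and 15–17, from 6-methoxy-2-tetralone).

Steps most likely to fail:

1. Step 6 (key step). The cuprate may add slowly to the hindered, β,β-disubstituted enone. The copper-containing enolate may then alkylate sluggishly at C9, which is crowded on both faces, so proton transfer from the bromoacetate or from product would return the unalkylated 10-methyl decalone or move the enolate to C7. Fallback, setting out from 8: run the Me2CuLi addition in the presence of TMSCl (which also accelerates the addition) and isolate the trimethylsilyl enol ether F1. Cleave purified F1 with MeLi in THF to the copper-free lithium enolate 10 and alkylate with 9 in THF/HMPA, returning to the route at 11.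

2. Step 4. The thermodynamic preference at C5 is small (one equatorial against one axial hydroxyl next to the gem-dimethyl carbon), so the equilibration may leave much of the C5 epimer. Because C3 is oxidised at the end, any C5 epimer carried forward would surface as the enantiomer of the target. Fallback, setting out from 5, reverses the relay so that C5 is set first and C3 follows. Hydrolyse 5 with oxalic acid to the isolable β,γ-enone 6 and oxidise its carbinol (Dess–Martin periodinane) to the achiral β,γ-unsaturated dione F2. Isomerise F2 with a cinchona-derived primary amine and a carboxylic acid cocatalyst (dienamine, enantioselective γ-protonation) to the conjugated (4aS)-enedione F3. Reduce the saturated C3 ketone of F3 chemoselectively with NaBH4 in EtOH at −20 °C; axial hydride delivery gives the equatorial carbinol with the C3 and C5 hydrogens cis, returning to the route at 7.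

3. Step 8. The small peracid may not discriminate well between the faces of the exocyclic alkene, and β-face attack would give the C8 epimer after reduction. Fallback, setting out from 12: dihydroxylate with OsO4 (cat.) and NMO, a bulkier reagent that should be confined to the equatorial α-side, to give the 8α-hydroxy-8-hydroxymethyl ester F4. Tosylate the primary hydroxyl selectively (TsCl, pyridine) to give F5. Treat F5 with LiAlH4, which removes the sulfonate (directly or through the α-epoxide) and reduces the ester, returning to the route at 14.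

Further compounds
F1 | step 6 | trimethylsilyl enol ether (C8–OTMS, C8=C9) of the 10β-methyl-5β-H cis-decalone, 3α-OTBS | C[Si](C)(C)OC1=C[C@@]2(C)CC[C@@H](O[Si](C)(C)C(C)(C)C)C(C)(C)[C@H]2CC1
F2 | step 4 | 5,5-dimethyl-3,4,7,8-tetrahydronaphthalene-2,6(1H,5H)-dione | O=C1CCC2=C(C1)CCC(=O)C2(C)C
F3 | step 4 | (4aS)-5,5-dimethyl-4,4a,7,8-tetrahydronaphthalene-2,6(3H,5H)-dione | O=C1C=C2CCC(=O)C(C)(C)[C@H]2CC1
F4 | step 8 | tert-butyl ester with 8α-OH and 8β-CH2OH (3α-OTBS; 5β-H; 9β arm; 10β-CH3) | CC(C)(C)OC(=O)C[C@@H]1[C@@]2(C)CC[C@@H](O[Si](C)(C)C(C)(C)C)C(C)(C)[C@H]2CC[C@@]1(CO)O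
F5 | step 8 | primary p-toluenesulfonate of F4 | CC(C)(C)OC(=O)C[C@@H]1[C@@]2(C)CC[C@@H](O[Si](C)(C)C(C)(C)C)C(C)(C)[C@H]2CC[C@@]1(COS(=O)(=O)c3ccc(C)cc3)O
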